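The bench chemist's noon run stood before me, and the new flask differs from it in the catalyst charge, 20 mol% against 28 mol%.

- noon: left-handed substrate 0.050 M; right-handed substrate 0.050 M; partner 0.80 equiv; protic impurity 2.5 mM; free catalyst 28 mol%; added ligand 31 mM; run made earlier
- flask: left-handed substrate 0.050 M; partner 0.800 equiv; protic impurity 2.50 mM; free catalyst 20 mol%; added ligand 31 mM; right-handed substrate 0.050 M; time 10 h

- noon (time / h: left-handed product / %, right-handed product / %, left-handed substrate / %): 0.333: 0.7, 0.5, 48.6; 1.00: 1.3, 0, 47.6; 1.50: 1.2, 0.7, 47.4; 2.50: 1.4, 2.4, 47.0; 4.00: 1.6, 4.2, 46.5; 5.00: 2.4, 4.9, 46.0; 6.00: 3.3, 5.6, 45.2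

(standard deviation of a reading: 0.5 percentage points)

- free catalyst is single-handed; left-handed substrate and right-handed substrate are mirror images of each other, charged as a racemate, each of them at the stated concentration
- an excess is the difference of the two amounts in percent of their sum
- an excess is below zero if the other one leads
- no earlier run changes the charge of free catalyst; that part of a forecast is a guess

1. excess of left-handed product over right-handed product in the product at 30 min
2. excess of left-handed product over right-handed product in the product at 10 h
3. part of the left-handed substrate and right-handed substrate charged together that has reacted at 10 h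

I followed one product molecule to its fork: does it leave left-handed or right-handed? The first question was whether the earliest reading could say. At 0.333 h in the noon run the two products differed by 0.2 percentage points against a scatter of 0.5 points, so it could not, and I held ea near zero.

The next question was what the later molecules chose. From 1.50 h to 6.00 h the noon run gained 2.1 points of left-handed product and 4.9 points of right-handed product, so the right-handed gain was larger. Their excess is −40.0 %; I call this excess among newly made product molecules the late excess. It is a reading, and each reading in it carries the same scatter. The whole product of the noon run at 6.00 h showed −25.8 %, with the early molecules counted in.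

The last question was whether the smaller charge moves the fork. No earlier run tells, so this is a guess: I assumed that both branches slow alike. By 10 h I expected late molecules to outweigh early ones, so I put eb near the late excess. Right-handed substrate was not read at noon, so I set no figure on cb.

The forecast gave ea 55 %, eb −18 % and cb 11.5 %, with the remark “The catalyst order is a guess.” Its eb stands above mine.

The flask gave ea 2.85 %, eb −42.7 % and cb 17.9 %.

    free catalyst + left-handed substrate ⇌ catalyst intermediate A (K = 32.3 M⁻¹, k = 0.524 M⁻¹ min⁻¹)
    free catalyst + right-handed substrate ⇌ catalyst intermediate B (K = 419 M⁻¹, k = 1.07 M⁻¹ min⁻¹)
    partner + catalyst intermediate A → free catalyst + left-handed product (k = 0.142 M⁻¹ min⁻¹)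
    partner + catalyst intermediate B → free catalyst + right-handed product (k = 0.0563 M⁻¹ min⁻¹)
    left-handed substrate ⇌ right-handed substrate (k = 2.04 × 10⁻⁴ min⁻¹)
    partner + protic impurity → quenched reagent (k = 0.238 M⁻¹ min⁻¹)
    free catalyst + added ligand ⇌ idle complex, settled at all times (K = 60.0 M⁻¹)

At 1.72 h the flask used partner 1.8 times as fast through catalyst intermediate B, to right-handed product, as through catalyst intermediate A, to left-handed product, and at 10.0 h catalyst intermediate B, the resting state, held 70.7 % of the catalyst against 8.73 % for catalyst intermediate A. Counted on newly made product, but over a different window, from 5.00 h to 10.0 h, this flask's late excess was −52.3 %, beside the −40.0 % read in the noon run from 1.50 h to 6.00 h, and the neighbour flask with 8 mol% of free catalyst ended with a whole excess of −46.0 % at 7.60 % reacted.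

All runs stem from a simulated flask on assumed constants.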